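**Retrosynthetic overview**
1. Target 35 ⇐ nonamethyl ether 34 by ninefold O‑demethylation; trans ring E ⇐ cis ring E by acid equilibration at C‑2′.
2. Ring E (second dihydrofuran) ⇐ enantioselective rhodium‑carbene C–H insertion into a 2,4‑dimethoxybenzyl ether; its diaryl ketone ⇐ aryllithium from tetracyclic bromide 24 + 3,5‑dimethoxybenzaldehyde.
3. Ring D (seven‑membered) ⇐ acid‑induced Friedel–Crafts closure of a stilbene‑derived C‑8 cation onto ring B; the stilbene ⇐ intermolecular aldol addition of the (2,4‑dimethoxyphenyl)acetic acid dianion to ring A aldehyde 19 (C‑7–C‑8 bond), then decarboxylative dehydration.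
4. Ring C (first dihydrofuran) ⇐ the same carbene C–H insertion into a 4‑methoxybenzyl ether; its ketone ⇐ mono‑lithiated dibromide 5 + 3,5‑dimethoxybenzaldehyde; ring A ⇐ methyl 3,5‑dihydroxybenzoate.
5. Order of ring formation: ring C → ring D (sets C‑8) → ring E; rings A, B and all pendant aryl rings are bought as arenes.

Assumption: Rh2(R‑PTAD)4 (= Rh2[(R)‑O2CCH(1‑adamantyl)(N‑phthalimido)]4, a dimer of divalent rhodium) gives the (3R)‑dihydrobenzofuran and Rh2(S‑PTAD)4 the (3S) one from these diaryldiazomethanes; if the sense is the reverse, the two catalysts are exchanged.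

Locants used for the polycycles: C‑2/C‑3 = O–CH(Ar)/CH of ring C; C‑7 = CH2 and C‑8 = CH(Ar) of ring D; C‑2′/C‑3′ = O–CH(Ar)/CH(Ar) of ring E; ring A is the central benzene, ring B the dimethoxybenzene inside ring D.

**Step 1**
Reactants: 1 methyl 3,5‑dihydroxybenzoate
Product: 2 methyl 3,5‑bis(methoxymethoxy)benzoate
Conditions: MOMCl (2.5 equiv), i‑Pr2NEt, CH2Cl2, 0 °C to rt
Reagents that add atoms: chloromethyl methyl ether (MOMCl), COCCl
Why: O‑alkylation (MOM protection) of both phenols keeps ring A symmetric and lets both oxygens be freed together later under mild acid.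

**Step 2**
Reactants: 2 methyl 3,5‑bis(methoxymethoxy)benzoate
Product: 3 [3,5‑bis(methoxymethoxy)phenyl]methanol
Conditions: LiAlH4, THF, 0 °C; then H2O, aq NaOH
Reagents that add atoms: none
Why: Hydride reduction of the ester gives the benzylic alcohol whose carbon becomes C‑7, the MOM acetals being inert to hydride.

**Step 3**
Reactants: 3 [3,5‑bis(methoxymethoxy)phenyl]methanol
Product: 4 [2,6‑dibromo‑3,5‑bis(methoxymethoxy)phenyl]methanol
Conditions: NBS (2.1 equiv), MeCN, 0 °C to rt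
Reagents that add atoms: N‑bromosuccinimide (NBS), O=C1CCC(=O)N1Br
Why: Electrophilic aromatic bromination occurs para to one alkoxy group and ortho to the other at the two equivalent positions flanking CH2OH, the position between the two alkoxy groups being the least accessible.

**Step 4**
Reactants: 4 [2,6‑dibromo‑3,5‑bis(methoxymethoxy)phenyl]methanol
Product: 5 tert‑butyl{[2,6‑dibromo‑3,5‑bis(methoxymethoxy)phenyl]methoxy}diphenylsilane
Conditions: TBDPSCl, imidazole, DMF, rt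
Reagents that add atoms: tert‑butyl(chloro)diphenylsilane (TBDPSCl), CC(C)(C)[Si](Cl)(c1ccccc1)c1ccccc1
Why: Silyl ether formation gives a bulky ether that survives the later acid, hydrazine and organolithium steps and is too hindered to migrate to an ortho aryllithium at −78 °C.

**Step 5**
Reactants: 5 tert‑butyl{[2,6‑dibromo‑3,5‑bis(methoxymethoxy)phenyl]methoxy}diphenylsilane; 6 3,5‑dimethoxybenzaldehyde
Product: 8 (RS)‑{3‑bromo‑2‑[(tert‑butyldiphenylsilyloxy)methyl]‑4,6‑bis(methoxymethoxy)phenyl}(3,5‑dimethoxyphenyl)methanol, via aryllithium 7 (not isolated)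
Conditions: n‑BuLi (1.05 equiv), THF, −78 °C, 10 min; then 6, −78 °C; H2O
Reagents that add atoms: none
Why: Bromine–lithium exchange of one of the two equivalent bromides (the electron‑rich aryllithium resists a second exchange) and 1,2‑addition to the aldehyde; the carbinol centre is racemic and is erased in step 6.

**Step 6**
Reactants: 8 the diarylmethanol
Product: 9 {3‑bromo‑2‑[(tert‑butyldiphenylsilyloxy)methyl]‑4,6‑bis(methoxymethoxy)phenyl}(3,5‑dimethoxyphenyl)methanone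
Conditions: Dess–Martin periodinane, CH2Cl2, rt
Reagents that add atoms: none
Why: Dess–Martin oxidation converts the hindered diarylcarbinol into the diaryl ketone under near‑neutral conditions that leave MOM and silyl ethers intact.

**Step 7**
Reactants: 9 the bis‑MOM ketone
Product: 10 {3‑bromo‑2‑[(tert‑butyldiphenylsilyloxy)methyl]‑4,6‑dihydroxyphenyl}(3,5‑dimethoxyphenyl)methanone
Conditions: 3 M aq HCl, MeOH/THF, 45 °C
Reagents that add atoms: none
Why: Acid‑catalysed transacetalisation to methanol removes both aryl MOM groups while the primary TBDPS ether and the aryl methyl ethers are stable.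

**Step 8**
Reactants: 10 the dihydroxy ketone
Product: 11 {3‑bromo‑2‑[(tert‑butyldiphenylsilyloxy)methyl]‑6‑hydroxy‑4‑(prop‑2‑en‑1‑yloxy)phenyl}(3,5‑dimethoxyphenyl)methanone
Conditions: allyl bromide (1.05 equiv), K2CO3, acetone, rt
Reagents that add atoms: allyl bromide, C=CCBr
Why: Williamson etherification is selective for the more acidic, non‑hydrogen‑bonded phenol para to the ketone (classical 2,4‑dihydroxyaryl ketone selectivity), and the allyl group is stable to all acid steps that follow.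

**Step 9**
Reactants: 11 the mono‑allyl ether; 12 4‑methoxybenzyl chloride
Product: 13 {3‑bromo‑2‑[(tert‑butyldiphenylsilyloxy)methyl]‑6‑[(4‑methoxyphenyl)methoxy]‑4‑(prop‑2‑en‑1‑yloxy)phenyl}(3,5‑dimethoxyphenyl)methanone
Conditions: K2CO3, n‑Bu4NI (cat.), DMF, 60 °C
Reagents that add atoms: none
Why: Williamson etherification of the remaining chelated phenol under more forcing conditions installs the 4‑methoxybenzyl group whose CH2 becomes C‑2.

**Step 10**
Reactants: 13 the ketone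
Product: 14 hydrazone of 13 (E/Z mixture)
Conditions: N2H4·H2O (20 equiv), AcOH (cat.), EtOH, 80 °C, sealed tube, Ar
Reagents that add atoms: hydrazine (used as the hydrate), NN
Why: Condensation of the hindered benzophenone with excess hydrazine gives the hydrazone, argon excluding diimide formation that could reduce the allyl group.

**Step 11**
Reactants: 14 the hydrazone
Product: 16 (2S,3R)‑5‑bromo‑4‑[(tert‑butyldiphenylsilyloxy)methyl]‑3‑(3,5‑dimethoxyphenyl)‑2‑(4‑methoxyphenyl)‑6‑(prop‑2‑en‑1‑yloxy)‑2,3‑dihydro‑1‑benzofuran (cis), via diaryldiazomethane 15 (not isolated)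
Conditions: MnO2, CH2Cl2, 0 °C, filter; filtrate added over 2 h to Rh2(R‑PTAD)4 (1 mol %), CH2Cl2, 0 °C
Reagents that add atoms: none
Why: MnO2 dehydrogenates the hydrazone to the diazo compound and the chiral dirhodium carboxylate converts it into a donor/donor carbene that undergoes enantioselective 1,5 C–H insertion into the OCH2Ar group, the catalyst setting C‑3 (R) and the concerted insertion giving cis C‑2 (S).

**Step 12**
Reactants: 16 the cis‑dihydrobenzofuran
Product: 17 (2R,3R)‑5‑bromo‑4‑[(tert‑butyldiphenylsilyloxy)methyl]‑3‑(3,5‑dimethoxyphenyl)‑2‑(4‑methoxyphenyl)‑6‑(prop‑2‑en‑1‑yloxy)‑2,3‑dihydro‑1‑benzofuran (trans)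
Conditions: TFA/CH2Cl2 (1:4), 0 °C to rt
Reagents that add atoms: none
Why: Acid‑mediated reversible heterolysis of the benzylic C‑2–O bond (anisyl‑stabilised cation) equilibrates C‑2 to the thermodynamically preferred trans isomer without touching C‑3.

**Step 13**
Reactants: 17 the trans silyl ether
Product: 18 [(2R,3R)‑5‑bromo‑3‑(3,5‑dimethoxyphenyl)‑2‑(4‑methoxyphenyl)‑6‑(prop‑2‑en‑1‑yloxy)‑2,3‑dihydro‑1‑benzofuran‑4‑yl]methanol
Conditions: n‑Bu4NF, THF, 0 °C to rt
Reagents that add atoms: none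
Why: Fluoride‑mediated desilylation frees the benzylic alcohol under non‑acidic conditions.

**Step 14**
Reactants: 18 the benzylic alcohol
Product: 19 (2R,3R)‑5‑bromo‑3‑(3,5‑dimethoxyphenyl)‑2‑(4‑methoxyphenyl)‑6‑(prop‑2‑en‑1‑yloxy)‑2,3‑dihydro‑1‑benzofuran‑4‑carbaldehyde
Conditions: Dess–Martin periodinane, CH2Cl2, 0 °C to rt
Reagents that add atoms: none
Why: Dess–Martin oxidation gives the aldehyde without over‑oxidation or epimerisation.

**Step 15**
Reactants: 19 the aldehyde; 20 (2,4‑dimethoxyphenyl)acetic acid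
Product: 22 3‑[(2R,3R)‑5‑bromo‑3‑(3,5‑dimethoxyphenyl)‑2‑(4‑methoxyphenyl)‑6‑(prop‑2‑en‑1‑yloxy)‑2,3‑dihydro‑1‑benzofuran‑4‑yl]‑2‑(2,4‑dimethoxyphenyl)‑3‑hydroxypropanoic acid (mixture at the two side‑chain centres), via dilithium enediolate 21 (not isolated)
Conditions: 20 (2.2 equiv), LiN(i‑Pr)2 (4.5 equiv), THF, −78 to 0 °C; then 19, −78 °C; AcOH quench at −78 °C
Reagents that add atoms: none
Why: Aldol addition (Ivanov type) of the carboxylic acid dianion to the aldehyde forms the C‑7–C‑8 bond and joins the third aryl unit, giving the β‑hydroxy acid directly so that no retro‑aldol‑prone ester hydrolysis is needed; the two new centres need no control because both are erased in steps 16 and 17.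

**Step 16**
Reactants: 22 the β‑hydroxy acid
Product: 23 (2R,3R)‑5‑bromo‑4‑[(E)‑2‑(2,4‑dimethoxyphenyl)ethenyl]‑3‑(3,5‑dimethoxyphenyl)‑2‑(4‑methoxyphenyl)‑6‑(prop‑2‑en‑1‑yloxy)‑2,3‑dihydro‑1‑benzofuran
Conditions: Me2NCH(OCH2CMe3)2 (4 equiv), CHCl3, rt to 60 °C
Reagents that add atoms: none
Why: Decarboxylative dehydration with a formamide acetal (anti fragmentation of the O‑activated β‑hydroxy carboxylate) gives the stilbene under neutral conditions, the neopentyl acetal avoiding ester formation.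

**Step 17**
Reactants: 23 the stilbene
Product: 24 (2R,3R,8R)‑tetracyclic bromide: ring A fused to ring C [C‑2 4‑methoxyphenyl], ring B (dimethoxy) joined to C‑3 and C‑8, C‑8 bearing 2,4‑dimethoxyphenyl, C‑7H2 on ring A; ring A also carries Br next to the C‑7 carbon and O‑allyl next to Br
Conditions: TFA (20 equiv), CH2Cl2 (5 mM), 0 °C to rt
Reagents that add atoms: none
Why: Protonation of the stilbene at C‑7 gives the C‑8 cation stabilised by the 2,4‑dimethoxyphenyl group, which ring B traps in an intramolecular Friedel–Crafts alkylation (the closure known for ε‑viniferin to ampelopsin B), C‑8 (R) being set by substrate control because ring B, held on one face by C‑3, attacks with the aryl group pseudo‑axial and turned away from its peri methoxy group.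

**Step 18**
Reactants: 24 the tetracyclic bromide; 6 3,5‑dimethoxybenzaldehyde
Product: 26 (2R,3R,8R)‑tetracyclic diarylmethanol: Br of 24 replaced by CH(OH)(3,5‑dimethoxyphenyl), carbinol epimers, via aryllithium 25 (not isolated)
Conditions: t‑BuLi (2.2 equiv), THF, −78 °C, 5 min; then 6, −78 °C; H2O
Reagents that add atoms: none
Why: Bromine–lithium exchange is faster than any deprotonation or attack on the allyl ether at −78 °C and the aryllithium adds to the aldehyde; the carbinol centre is erased in step 19.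

**Step 19**
Reactants: 26 the diarylmethanol
Product: 27 (2R,3R,8R)‑tetracyclic ketone: ring A bearing C(=O)(3,5‑dimethoxyphenyl) between the C‑7 carbon and the O‑allyl carbon
Conditions: Dess–Martin periodinane, CH2Cl2, rt
Reagents that add atoms: none
Why: Dess–Martin oxidation gives the second diaryl ketone without affecting the dihydrobenzofuran or the allyl ether.

**Step 20**
Reactants: 27 the allyl ether ketone
Product: 28 (2R,3R,8R)‑tetracyclic hydroxy ketone: O‑allyl of 27 replaced by OH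
Conditions: Pd(PPh3)4 (5 mol %), morpholine (5 equiv), THF, rt
Reagents that add atoms: none
Why: Tsuji–Trost deallylation: zerovalent palladium forms a π‑allyl complex that morpholine intercepts, freeing the phenol under neutral conditions (the aryl bromide is already gone).

**Step 21**
Reactants: 28 the phenol; 29 2,4‑dimethoxybenzyl alcohol
Product: 30 (2R,3R,8R)‑tetracyclic ketone with the ring A oxygen as 2,4‑dimethoxybenzyl ether
Conditions: 29 (1.5 equiv), PPh3, DIAD, THF, 0 °C to rt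
Reagents that add atoms: none
Why: Mitsunobu etherification attaches the 2,4‑dimethoxybenzyl group, whose chloride is too unstable to handle, and its CH2 becomes C‑2′.

**Step 22**
Reactants: 30 the ketone
Product: 31 hydrazone of 30 (E/Z mixture)
Conditions: N2H4·H2O (20 equiv), AcOH (cat.), EtOH, 80 °C, sealed tube, Ar
Reagents that add atoms: hydrazine (used as the hydrate), NN
Why: Hydrazone condensation as in step 10, the acid‑labile benzyl ether and dihydrobenzofuran being stable to hydrazine.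

**Step 23**
Reactants: 31 the hydrazone
Product: 33 (2R,3R,8R,2′R,3′S)‑hexacyclic nonamethyl ether with cis ring E, via diaryldiazomethane 32 (not isolated)
Conditions: MnO2, CH2Cl2, 0 °C, filter; filtrate added over 2 h to Rh2(S‑PTAD)4 (2 mol %), CH2Cl2, 0 °C
Reagents that add atoms: none
Why: Oxidation to the diazo compound and enantioselective rhodium‑carbene 1,5 C–H insertion as in step 11, now with the enantiomeric catalyst so that C‑3′ is set S under catalyst control (C‑2′ cis, R), insertion into C‑8–H being excluded because ring D holds C‑8 away from the carbene.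

**Step 24**
Reactants: 33 the cis ring E compound
Product: 34 (2R,3R,8R,2′S,3′S)‑hexacyclic nonamethyl ether (both dihydrofuran rings trans)
Conditions: TFA (5 equiv), CH2Cl2, 0 °C
Reagents that add atoms: none
Why: Acid‑induced opening and reclosure of the very labile 2,4‑dimethoxybenzylic C‑2′–O bond equilibrates C‑2′ to the trans isomer (S) while C‑3′ is untouched.

**Step 25**
Reactants: 34 the nonamethyl ether
Product: 35 target, (2R,3R,8R,2′S,3′S)‑nonaphenol CNP0283541.1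
Conditions: BBr3 (30 equiv), CH2Cl2, −78 °C to rt; then H2O
Reagents that add atoms: none
Why: Lewis‑acid cleavage of the nine aryl methyl ethers (BBr3 demethylation), in which the benzylic ether bonds may open reversibly but reclose to the thermodynamic trans rings so that no stereocentre is lost.

**Compound list**
1 | methyl 3,5‑dihydroxybenzoate | COC(=O)c1cc(O)cc(O)c1 | starting material
2 | methyl 3,5‑bis(methoxymethoxy)benzoate | COCOc1cc(OCOC)cc(c1)C(=O)OC | intermediate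
3 | [3,5‑bis(methoxymethoxy)phenyl]methanol | COCOc1cc(CO)cc(OCOC)c1 | intermediate
4 | [2,6‑dibromo‑3,5‑bis(methoxymethoxy)phenyl]methanol | OCc1c(Br)c(OCOC)cc(OCOC)c1Br | intermediate
5 | tert‑butyl{[2,6‑dibromo‑3,5‑bis(methoxymethoxy)phenyl]methoxy}diphenylsilane | CC(C)(C)[Si](OCc1c(Br)c(OCOC)cc(OCOC)c1Br)(c1ccccc1)c1ccccc1 | intermediate
6 | 3,5‑dimethoxybenzaldehyde | COc1cc(C=O)cc(OC)c1 | starting material
7 | {3‑bromo‑2‑[(tert‑butyldiphenylsilyloxy)methyl]‑4,6‑bis(methoxymethoxy)phenyl}lithium | COCOc1cc(OCOC)c(Br)c(CO[Si](c2ccccc2)(c2ccccc2)C(C)(C)C)c1[Li] | intermediate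
8 | (RS)‑{3‑bromo‑2‑[(tert‑butyldiphenylsilyloxy)methyl]‑4,6‑bis(methoxymethoxy)phenyl}(3,5‑dimethoxyphenyl)methanol | COCOc1cc(OCOC)c(Br)c(CO[Si](c2ccccc2)(c2ccccc2)C(C)(C)C)c1C(O)c1cc(OC)cc(OC)c1 | intermediate
9 | {3‑bromo‑2‑[(tert‑butyldiphenylsilyloxy)methyl]‑4,6‑bis(methoxymethoxy)phenyl}(3,5‑dimethoxyphenyl)methanone | COCOc1cc(OCOC)c(Br)c(CO[Si](c2ccccc2)(c2ccccc2)C(C)(C)C)c1C(=O)c1cc(OC)cc(OC)c1 | intermediate
10 | {3‑bromo‑2‑[(tert‑butyldiphenylsilyloxy)methyl]‑4,6‑dihydroxyphenyl}(3,5‑dimethoxyphenyl)methanone | Oc1cc(O)c(Br)c(CO[Si](c2ccccc2)(c2ccccc2)C(C)(C)C)c1C(=O)c1cc(OC)cc(OC)c1 | intermediate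
11 | {3‑bromo‑2‑[(tert‑butyldiphenylsilyloxy)methyl]‑6‑hydroxy‑4‑(prop‑2‑en‑1‑yloxy)phenyl}(3,5‑dimethoxyphenyl)methanone | Oc1cc(OCC=C)c(Br)c(CO[Si](c2ccccc2)(c2ccccc2)C(C)(C)C)c1C(=O)c1cc(OC)cc(OC)c1 | intermediate
12 | 4‑methoxybenzyl chloride | COc1ccc(CCl)cc1 | starting material
13 | {3‑bromo‑2‑[(tert‑butyldiphenylsilyloxy)methyl]‑6‑[(4‑methoxyphenyl)methoxy]‑4‑(prop‑2‑en‑1‑yloxy)phenyl}(3,5‑dimethoxyphenyl)methanone | COc1ccc(COc2cc(OCC=C)c(Br)c(CO[Si](c3ccccc3)(c3ccccc3)C(C)(C)C)c2C(=O)c2cc(OC)cc(OC)c2)cc1 | intermediate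
14 | hydrazone of 13 (E/Z mixture) | COc1ccc(COc2cc(OCC=C)c(Br)c(CO[Si](c3ccccc3)(c3ccccc3)C(C)(C)C)c2C(=NN)c2cc(OC)cc(OC)c2)cc1 | intermediate
15 | diazo compound from 14, aryl(3,5‑dimethoxyphenyl)diazomethane | COc1ccc(COc2cc(OCC=C)c(Br)c(CO[Si](c3ccccc3)(c3ccccc3)C(C)(C)C)c2C(=[N+]=[N-])c2cc(OC)cc(OC)c2)cc1 | intermediate
16 | (2S,3R)‑5‑bromo‑4‑[(tert‑butyldiphenylsilyloxy)methyl]‑3‑(3,5‑dimethoxyphenyl)‑2‑(4‑methoxyphenyl)‑6‑(prop‑2‑en‑1‑yloxy)‑2,3‑dihydro‑1‑benzofuran (cis) | COc1ccc([C@H]2Oc3cc(OCC=C)c(Br)c(CO[Si](c4ccccc4)(c4ccccc4)C(C)(C)C)c3[C@H]2c2cc(OC)cc(OC)c2)cc1 | intermediate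
17 | (2R,3R)‑5‑bromo‑4‑[(tert‑butyldiphenylsilyloxy)methyl]‑3‑(3,5‑dimethoxyphenyl)‑2‑(4‑methoxyphenyl)‑6‑(prop‑2‑en‑1‑yloxy)‑2,3‑dihydro‑1‑benzofuran (trans) | COc1ccc([C@@H]2Oc3cc(OCC=C)c(Br)c(CO[Si](c4ccccc4)(c4ccccc4)C(C)(C)C)c3[C@H]2c2cc(OC)cc(OC)c2)cc1 | intermediate
18 | [(2R,3R)‑5‑bromo‑3‑(3,5‑dimethoxyphenyl)‑2‑(4‑methoxyphenyl)‑6‑(prop‑2‑en‑1‑yloxy)‑2,3‑dihydro‑1‑benzofuran‑4‑yl]methanol | COc1ccc([C@@H]2Oc3cc(OCC=C)c(Br)c(CO)c3[C@H]2c2cc(OC)cc(OC)c2)cc1 | intermediate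
19 | (2R,3R)‑5‑bromo‑3‑(3,5‑dimethoxyphenyl)‑2‑(4‑methoxyphenyl)‑6‑(prop‑2‑en‑1‑yloxy)‑2,3‑dihydro‑1‑benzofuran‑4‑carbaldehyde | COc1ccc([C@@H]2Oc3cc(OCC=C)c(Br)c(C=O)c3[C@H]2c2cc(OC)cc(OC)c2)cc1 | intermediate
20 | (2,4‑dimethoxyphenyl)acetic acid | COc1ccc(CC(=O)O)c(OC)c1 | starting material
21 | dilithium 2‑(2,4‑dimethoxyphenyl)ethene‑1,1‑diolate | [Li+].[Li+].COc1ccc(C=C([O-])[O-])c(OC)c1 | intermediate
22 | 3‑[(2R,3R)‑5‑bromo‑3‑(3,5‑dimethoxyphenyl)‑2‑(4‑methoxyphenyl)‑6‑(prop‑2‑en‑1‑yloxy)‑2,3‑dihydro‑1‑benzofuran‑4‑yl]‑2‑(2,4‑dimethoxyphenyl)‑3‑hydroxypropanoic acid (side‑chain centres undefined) | COc1ccc([C@@H]2Oc3cc(OCC=C)c(Br)c(C(O)C(C(=O)O)c4ccc(OC)cc4OC)c3[C@H]2c2cc(OC)cc(OC)c2)cc1 | intermediate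
23 | (2R,3R)‑5‑bromo‑4‑[(E)‑2‑(2,4‑dimethoxyphenyl)ethenyl]‑3‑(3,5‑dimethoxyphenyl)‑2‑(4‑methoxyphenyl)‑6‑(prop‑2‑en‑1‑yloxy)‑2,3‑dihydro‑1‑benzofuran | COc1ccc([C@@H]2Oc3cc(OCC=C)c(Br)c(/C=C/c4ccc(OC)cc4OC)c3[C@H]2c2cc(OC)cc(OC)c2)cc1 | intermediate
24 | (2R,3R,8R)‑tetracyclic bromide (rings A–D; ring A with Br and O‑allyl) | COc1ccc([C@@H]2Oc3cc(OCC=C)c(Br)c4c3[C@H]2c2cc(OC)cc(OC)c2[C@@H](c2ccc(OC)cc2OC)C4)cc1 | intermediate
25 | (2R,3R,8R)‑tetracyclic aryllithium (Li in place of Br of 24) | COc1ccc([C@@H]2Oc3cc(OCC=C)c([Li])c4c3[C@H]2c2cc(OC)cc(OC)c2[C@@H](c2ccc(OC)cc2OC)C4)cc1 | intermediate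
26 | (2R,3R,8R)‑tetracyclic diarylmethanol (CH(OH)(3,5‑dimethoxyphenyl) in place of Br; carbinol epimers) | COc1ccc([C@@H]2Oc3cc(OCC=C)c(C(O)c5cc(OC)cc(OC)c5)c4c3[C@H]2c2cc(OC)cc(OC)c2[C@@H](c2ccc(OC)cc2OC)C4)cc1 | intermediate
27 | (2R,3R,8R)‑tetracyclic 3,5‑dimethoxybenzoyl ketone, O‑allyl | COc1ccc([C@@H]2Oc3cc(OCC=C)c(C(=O)c5cc(OC)cc(OC)c5)c4c3[C@H]2c2cc(OC)cc(OC)c2[C@@H](c2ccc(OC)cc2OC)C4)cc1 | intermediate
28 | (2R,3R,8R)‑tetracyclic 3,5‑dimethoxybenzoyl ketone, free ortho phenol | COc1ccc([C@@H]2Oc3cc(O)c(C(=O)c5cc(OC)cc(OC)c5)c4c3[C@H]2c2cc(OC)cc(OC)c2[C@@H](c2ccc(OC)cc2OC)C4)cc1 | intermediate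
29 | 2,4‑dimethoxybenzyl alcohol | COc1ccc(CO)c(OC)c1 | starting material
30 | (2R,3R,8R)‑tetracyclic 3,5‑dimethoxybenzoyl ketone, 2,4‑dimethoxybenzyl ether | COc1ccc([C@@H]2Oc3cc(OCc6ccc(OC)cc6OC)c(C(=O)c5cc(OC)cc(OC)c5)c4c3[C@H]2c2cc(OC)cc(OC)c2[C@@H](c2ccc(OC)cc2OC)C4)cc1 | intermediate
31 | hydrazone of 30 (E/Z mixture) | COc1ccc([C@@H]2Oc3cc(OCc6ccc(OC)cc6OC)c(C(=NN)c5cc(OC)cc(OC)c5)c4c3[C@H]2c2cc(OC)cc(OC)c2[C@@H](c2ccc(OC)cc2OC)C4)cc1 | intermediate
32 | diazo compound from 31 | COc1ccc([C@@H]2Oc3cc(OCc6ccc(OC)cc6OC)c(C(=[N+]=[N-])c5cc(OC)cc(OC)c5)c4c3[C@H]2c2cc(OC)cc(OC)c2[C@@H](c2ccc(OC)cc2OC)C4)cc1 | intermediate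
33 | (2R,3R,8R,2′R,3′S)‑hexacyclic nonamethyl ether, ring E cis | COc1ccc([C@@H]2Oc3cc4c(c5c3[C@H]2c2cc(OC)cc(OC)c2[C@@H](c2ccc(OC)cc2OC)C5)[C@H](c2cc(OC)cc(OC)c2)[C@H](c2ccc(OC)cc2OC)O4)cc1 | intermediate
34 | (2R,3R,8R,2′S,3′S)‑hexacyclic nonamethyl ether, both dihydrofuran rings trans | COc1ccc([C@@H]2Oc3cc4c(c5c3[C@H]2c2cc(OC)cc(OC)c2[C@@H](c2ccc(OC)cc2OC)C5)[C@H](c2cc(OC)cc(OC)c2)[C@@H](c2ccc(OC)cc2OC)O4)cc1 | intermediate
35 | CNP0283541.1, (2R,3R,8R,2′S,3′S)‑nonaphenol | Oc1ccc([C@@H]2Oc3cc4c(c5c3[C@H]2c2cc(O)cc(O)c2[C@@H](c2ccc(O)cc2O)C5)[C@H](c2cc(O)cc(O)c2)[C@@H](c2ccc(O)cc2O)O4)cc1 | target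

**Step count and risks**
Total steps: 25. Longest linear sequence: 25 steps (1 → 35); 6 (used twice), 12, 20 and 29 enter directly.

The three steps most likely to fail:

Step 11 (hindered hydrazone/diazo formation and enantioselective C–H insertion; step 23 carries the same risk). The fallback sets out from ketone 13 and comes back at 17. Corey–Chaykovsky methylenation of 13 (Me3S+ I−, KOt‑Bu, DMSO/THF) would give the racemic 2,2‑diaryloxirane F1. ZnI2 in benzene would rearrange it (Meinwald hydride shift) to the diarylacetaldehyde F2. Addition of 4‑MeOC6H4MgBr (THF, −78 °C) would give the secondary alcohol F3. TFA in CH2Cl2 with 1,3,5‑trimethoxybenzene as cation trap would cleave the 4‑methoxybenzyl ether and close the freed phenol onto the anisyl‑stabilised benzylic cation, giving the racemic trans‑dihydrobenzofuran, that is 17 together with its (2S,3S) enantiomer F4. Preparative HPLC on a chiral stationary phase then delivers 17.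

Step 15 (addition to a di‑ortho‑substituted aldehyde, retro‑aldol on work‑up). The fallback sets out from aldehyde 19 and comes back at stilbene 23. A Horner–Wadsworth–Emmons olefination of 19 with diethyl (2,4‑dimethoxybenzyl)phosphonate (NaH, THF, 0 °C to rt) gives 23 in one operation and bypasses 22; it makes no new compound F0.

Step 25 (nine methyl ethers beside two acid‑labile benzylic ether bonds). The fallback sets out from 34 and comes back at 35. Nucleophilic demethylation with EtSNa in DMF at 140 °C cleaves the methyl ethers by thiolate attack at methyl with no Lewis acid present, so the benzylic C–O bonds are not ionised; it makes no new compound F0.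

**Further compounds**
F1 | step 11 | 2‑{3‑bromo‑2‑[(tert‑butyldiphenylsilyloxy)methyl]‑6‑[(4‑methoxyphenyl)methoxy]‑4‑(prop‑2‑en‑1‑yloxy)phenyl}‑2‑(3,5‑dimethoxyphenyl)oxirane (racemic) | COc1ccc(COc2cc(OCC=C)c(Br)c(CO[Si](c3ccccc3)(c3ccccc3)C(C)(C)C)c2C4(CO4)c5cc(OC)cc(OC)c5)cc1
F2 | step 11 | 2‑{3‑bromo‑2‑[(tert‑butyldiphenylsilyloxy)methyl]‑6‑[(4‑methoxyphenyl)methoxy]‑4‑(prop‑2‑en‑1‑yloxy)phenyl}‑2‑(3,5‑dimethoxyphenyl)acetaldehyde (racemic) | COc1ccc(COc2cc(OCC=C)c(Br)c(CO[Si](c3ccccc3)(c3ccccc3)C(C)(C)C)c2C(C=O)c5cc(OC)cc(OC)c5)cc1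
F3 | step 11 | 2‑{3‑bromo‑2‑[(tert‑butyldiphenylsilyloxy)methyl]‑6‑[(4‑methoxyphenyl)methoxy]‑4‑(prop‑2‑en‑1‑yloxy)phenyl}‑2‑(3,5‑dimethoxyphenyl)‑1‑(4‑methoxyphenyl)ethan‑1‑ol (racemic diastereomer mixture) | COc1ccc(COc2cc(OCC=C)c(Br)c(CO[Si](c3ccccc3)(c3ccccc3)C(C)(C)C)c2C(C(O)c6ccc(OC)cc6)c5cc(OC)cc(OC)c5)cc1
F4 | step 11 | (2S,3S)‑5‑bromo‑4‑[(tert‑butyldiphenylsilyloxy)methyl]‑3‑(3,5‑dimethoxyphenyl)‑2‑(4‑methoxyphenyl)‑6‑(prop‑2‑en‑1‑yloxy)‑2,3‑dihydro‑1‑benzofuran (enantiomer of 17) | COc1ccc([C@H]2Oc3cc(OCC=C)c(Br)c(CO[Si](c4ccccc4)(c4ccccc4)C(C)(C)C)c3[C@@H]2c2cc(OC)cc(OC)c2)cc1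
F0 | step 15 | none | none
F0 | step 25 | none | none
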